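## Structural features

The target is a flavan. A benzene ring (ring A) is fused through C4a–C8a to a dihydropyran (ring C: O1, C2, C3, C4), and a 2,4-dihydroxyphenyl ring (ring B) sits on C2. Ring A carries OH at C5, OMe at C7 and a 3-methylbut-2-enyl (prenyl) group at C8, so only C6 bears hydrogen and the three ring A oxygens form a phloroglucinol pattern. C2 is the only stereocentre and is (S); it has no stereogenic neighbour. It is an ether carbon benzylic to the electron-rich ring B, so it can ionise under acid, and it can open through a quinone methide once the 2'- or 4'-phenol is deprotonated; either process would racemise it. The trisubstituted prenyl alkene is sensitive to acid and to unselective hydrogenation, and the free phenols are oxidisable. The real difficulties are to set and keep C2, to build ring A with O1 distinguished from the two other oxygens, and to saturate C3–C4 without touching the prenyl group. The key step uses the C3–C4 bond of ring C: C4 is benzylic on C4a of ring A and C3 is the neighbour of the O1-bearing C2, so the bond can be made as a C3=C4 alkene from a vinyl group on C4a and the alkene of an O1–C2 allyl ether.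

## Logic of the disconnections

17 is traced back to 16 by cutting three phenolic O–Si bonds. This keeps the oxidisable, quinone-methide-prone phenols masked until the end and makes every earlier intermediate a base-stable ether. The forward step must remove three aryl silyl ethers without strong acid or free phenoxide, which acetic-acid-buffered fluoride can do.

16 is traced back to 15 by turning the C3–C4 single bond into a C3=C4 double bond. This is what allows ring C to come from two alkenes. The forward step must reduce a cis-disubstituted ring alkene and spare both the trisubstituted side-chain alkene and the benzylic C2–O1 bond; diimide at room temperature is chosen for that.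

15 is traced back to 14 by cutting C3=C4 in the metathesis sense, leaving a vinyl group on C4a and the vinyl group of an allyl ether on O1. Ring C disappears and an acyclic diaryl-type ether with one stereocentre remains. The forward step needs a carbene catalyst that joins the two terminal alkenes, ignores the prenyl alkene and does not shift the allyl ether double bond.

14 is traced back to 13 and 12 by cutting O1–C2. The molecule falls into a ring A half and a ring B half of similar size, and C2 is created in a catalyst-controlled step. The forward step must be branched-selective and enantioselective with a doubly ortho-substituted aryloxide and an electron-rich allyl unit. The precursor keeps three triisopropylsilyl ethers; the design is tightened on the electrophile side, where a tert-butyl carbonate replaces a methyl carbonate so that the alkoxide released is non-nucleophilic.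

13 is traced back through 6 to 5 by cutting the O–Li bond and the C4=CH2 double bond. The styrene becomes an aldehyde, whose carbon is the future C4. The forward methylenation must run on a hindered aldehyde next to a free phenol.

5 is traced back to 4 by cutting the O–Si bond at the oxygen that becomes O5. The forward step must distinguish two chelated phenols; the prenyl group beside one of them provides the steric bias.

4 is traced back to 2 and 3 by cutting the C8–CH2 bond of the prenyl group. The two open ring positions of 2 are equivalent, so no regiochemical question arises. The forward step must favour C- over O-alkylation.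

2 is traced back to 1 by cutting the O–CH3 bond. The forward step must methylate only the hydroxyl that is not hydrogen-bonded to the formyl group.

12 is traced back through 11 to 10 by cutting the carbonate O–C(=O) bond. This is a simple activation of an allylic alcohol; the forward step must avoid acid, because the cinnamyl system is electron-rich.

10 is traced back to 9 by raising the oxidation level of the terminal carbon from alcohol to ester. The forward step is a 1,2-reduction that must leave the alkene alone.

9 is traced back to 8 by cutting the alkene C=C bond. The carbon added here becomes C3 and the aldehyde carbon of 8 becomes C2. The forward olefination must give the (E)-alkene under conditions mild to aryl silyl ethers.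

8 is traced back to 7 by cutting two O–Si bonds; the forward step is a double silylation.

## Other disconnections considered

Alternative 1: The cut runs through ring A itself. C4a–C5, C8–C8a and C5–C6 are disconnected, so ring A would be assembled from the cyclobutenone A2 and the siloxyalkyne A3, which already carries the C4–C3–C2 chain and the C2 carbinol. On heating, A2 would open to a vinylketene that adds to A3; ring opening and six-electron electrocyclisation of the adduct would give the phenol A1.
- In its favour: every ring A substituent is placed by the connectivity of the two partners. No C- versus O-prenylation and no differentiation of two similar phenols is needed, and on this point it is better than the chosen plan.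
- Also in its favour: the carbinol would come from an asymmetric ketone reduction, a more routine operation than step 9, and C3–C4 is saturated from the start, so no alkene has to be reduced beside the prenyl group.
- Against it: the phenol set free in A1 is the C5 oxygen, because it derives from the ketene carbonyl. The oxygen that must become O1 emerges as the triisopropylsilyl ether. Ring C could be closed only after capping the C5 phenol, removing two silyl ethers and displacing the secondary alcohol with inversion in a Mitsunobu reaction.
- Against it: a carbinol benzylic to a 2,4-dioxygenated ring may ionise in that displacement and lose configuration, and the methoxymethyl ethers would finally need acid, which the C2–O1 bond and the prenyl group tolerate poorly.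
- Comparison: the pericyclic cascade is mechanistically sound and regiochemically defined. A2 and A3 each need several steps, so the chosen plan is clearly shorter, and it places the risk to C2 in an early catalytic step and not in a late substitution.

Alternative 2: O1–C8a and C4–C4a are cut, giving the silyl triflate A5 as an aryne precursor and the chloro alcohol A6. Fluoride (CsF with 18-crown-6) would release the C4a–C8a aryne, the sodium alkoxide of A6 would add at C8a, and the aryl anion at C4a would displace chloride to give the flavan A4.
- In its favour: ring C would be closed at the flavan oxidation level in one step with two new bonds. The C2–O bond of A6 is never broken, so the stereocentre comes intact from a routine asymmetric reduction of a 3-chloropropiophenone. No alkene reduction next to the prenyl group is needed. On these points it is the equal or the better of the chosen plan.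
- Against it: A5 is a hexasubstituted benzene whose regiodefined synthesis would be long.
- Against it: the C5 alkoxy group should direct the nucleophile to the distal aryne carbon C8a, which is the required sense, but C8a is also the carbon flanked by the prenyl group.
- Against it: a secondary alkoxide is a modest aryne trap, and the short-lived aryl anion must cyclise faster than it is protonated. The methoxymethyl ethers again call for acid at the end.
- Comparison: the step count after the key step is lower than in the chosen plan, but the total is higher because of A5, and the key step rests on thinner precedent than ring-closing metathesis to 2H-chromenes.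

Alternative 3: C3–C4 and O1–C2 are cut, giving the hydroxybenzyl alcohol A8 and the hydroxystyrene A9. A chiral phosphoric acid would dehydrate A8 to its ortho-quinone methide, which adds A9 in a formal [4+2] cycloaddition to give the flavan A7, closing ring C and setting C2 in one step.
- In its favour: this is the most convergent plan. Two bonds, the ring and the stereocentre are made together, directly at the saturated level, and only desilylation follows. On step economy it is better than the chosen plan. A8 would come from an aldehyde of the same kind as 5 by hydride reduction, so the ring A chemistry is shared.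
- Against it: the quinone methide from A8 is unsubstituted at the methide carbon. Such species form less readily from a primary benzylic alcohol under Brønsted acid and oligomerise easily, and enantiocontrol is best established for aryl-substituted quinone methides.
- Against it: the free phenol of A8 stands ortho to the prenyl group, and acid could close a dimethylchroman there.
- Comparison: the endgame is equal to that of the chosen plan (fluoride only), but C2 would depend on a catalyst–substrate match that is less predictable than the allylic etherification followed by a stereochemically innocent metathesis.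

Key step: step 10

Assumption: the (Sa,S,S) antipode of the phosphoramidite is taken as the one that delivers the (S)-ether in step 9; the (Ra,R,R) antipode, equally available, is used if the sense of induction proves opposite.

## Steps

Step 1
Reactants: 1 2,4,6-trihydroxybenzaldehyde
Product: 2 2,6-dihydroxy-4-methoxybenzaldehyde
Conditions: Me2SO4 (1.0 equiv), K2CO3 (1.0 equiv), acetone, 0 °C → rt
Reagents that add atoms: dimethyl sulfate, COS(=O)(=O)OC
Why: Williamson O-methylation; the 4-OH is the only hydroxyl not hydrogen-bonded to the formyl group and the most acidic, so one equivalent of base and a hard methyl donor should alkylate it selectively on oxygen.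

Step 2
Reactants: 2 2,6-dihydroxy-4-methoxybenzaldehyde; 3 prenyl bromide
Product: 4 2,6-dihydroxy-4-methoxy-3-(3-methylbut-2-enyl)benzaldehyde
Conditions: 3 (1.1 equiv), 10% aq. KOH, 0 °C → rt
Reagents that add atoms: none
Why: C-alkylation of a phloroglucinol-type phenoxide by SN2 on the allylic bromide; in water the oxygens are strongly solvated, which favours attack through carbon. The two open ring positions are equivalent by symmetry, so only one mono-C-prenyl isomer can form.

Step 3
Reactants: 4 2,6-dihydroxy-4-methoxy-3-(3-methylbut-2-enyl)benzaldehyde
Product: 5 2-hydroxy-4-methoxy-3-(3-methylbut-2-enyl)-6-(triisopropylsilyloxy)benzaldehyde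
Conditions: i-Pr3SiCl (1.05 equiv), imidazole, DMF, 0 °C
Reagents that add atoms: triisopropylsilyl chloride, CC(C)[Si](Cl)(C(C)C)C(C)C
Why: Sterically controlled monosilylation; the C2 hydroxyl is flanked by the prenyl methylene while the C6 hydroxyl has a ring hydrogen beside it, so the bulky silyl chloride should take the C6 oxygen. The remaining C2 phenol stays hydrogen-bonded to the aldehyde, which slows a second silylation.

Step 4
Reactants: 5 2-hydroxy-4-methoxy-3-(3-methylbut-2-enyl)-6-(triisopropylsilyloxy)benzaldehyde
Product: 6 3-methoxy-2-(3-methylbut-2-enyl)-5-(triisopropylsilyloxy)-6-vinylphenol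
Conditions: Ph3PCH3Br (3.0 equiv), KOt-Bu (2.9 equiv), THF, 0 °C → rt
Reagents that add atoms: methyltriphenylphosphonium bromide, C[P+](c1ccccc1)(c1ccccc1)c1ccccc1.[Br-]
Why: Wittig methylenation; one equivalent of ylide is consumed by the phenol and the excess converts the aldehyde into the vinyl group, the usual way from salicylaldehydes to 2-vinylphenols. The silyl ether is meta to the phenoxide and cannot migrate to it; 6 is used promptly because electron-rich vinylphenols are acid-sensitive.

Step 5
Reactants: 7 2,4-dihydroxybenzaldehyde
Product: 8 2,4-bis(triisopropylsilyloxy)benzaldehyde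
Conditions: i-Pr3SiCl (2.4 equiv), imidazole, DMF, rt → 40 °C
Reagents that add atoms: triisopropylsilyl chloride, CC(C)[Si](Cl)(C(C)C)C(C)C
Why: Imidazole-promoted silylation of both phenols; triisopropylsilyl ethers are chosen because they should survive ylide, hydride, aryloxide and tert-butoxide and still fall to fluoride at the end.

Step 6
Reactants: 8 2,4-bis(triisopropylsilyloxy)benzaldehyde
Product: 9 ethyl (E)-3-[2,4-bis(triisopropylsilyloxy)phenyl]prop-2-enoate
Conditions: Ph3P=CHCO2Et (1.3 equiv), toluene, 80 °C
Reagents that add atoms: (ethoxycarbonylmethylene)triphenylphosphorane, CCOC(=O)C=P(c1ccccc1)(c1ccccc1)c1ccccc1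
Why: Wittig olefination with a stabilised ylide gives the (E)-cinnamate under neutral conditions and avoids basic phosphonate anions that could attack the aryl silyl ethers.

Step 7
Reactants: 9 ethyl (E)-3-[2,4-bis(triisopropylsilyloxy)phenyl]prop-2-enoate
Product: 10 (E)-3-[2,4-bis(triisopropylsilyloxy)phenyl]prop-2-en-1-ol
Conditions: i-Bu2AlH (2.4 equiv), CH2Cl2, −78 °C; aq. potassium sodium tartrate
Reagents that add atoms: none
Why: 1,2-Reduction of the conjugated ester by the aluminium hydride at low temperature gives the allylic alcohol and leaves the alkene and silyl ethers alone; the neutral tartrate work-up protects the acid-sensitive electron-rich cinnamyl alcohol.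

Step 8
Reactants: 10 (E)-3-[2,4-bis(triisopropylsilyloxy)phenyl]prop-2-en-1-ol
Product: 12 tert-butyl (E)-3-[2,4-bis(triisopropylsilyloxy)phenyl]prop-2-enyl carbonate, via lithium alkoxide 11 (not isolated)
Conditions: n-BuLi (1.0 equiv), THF, −78 °C; then Boc2O (1.1 equiv), −78 °C → rt; H2O
Reagents that add atoms: di-tert-butyl dicarbonate, CC(C)(C)OC(=O)OC(=O)OC(C)(C)C; n-butyllithium, [Li]CCCC (supplies the lithium of 11 only)
Why: Acylation of the preformed lithium alkoxide with the dicarbonate gives the mixed carbonate without acid. The tert-butyl carbonate is preferred to a methyl carbonate because the tert-butoxide released in step 9 is a poor nucleophile and will not compete with the hindered aryloxide or attack the silyl ethers.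

Step 9
Reactants: 6 3-methoxy-2-(3-methylbut-2-enyl)-5-(triisopropylsilyloxy)-6-vinylphenol; 12 tert-butyl (E)-3-[2,4-bis(triisopropylsilyloxy)phenyl]prop-2-enyl carbonate
Product: 14 (S)-1-[2,4-bis(triisopropylsilyloxy)phenyl]prop-2-enyl 3-methoxy-2-(3-methylbut-2-enyl)-5-(triisopropylsilyloxy)-6-vinylphenyl ether, via lithium aryloxide 13 (not isolated)
Conditions: 6, LiN(SiMe3)2 (1.0 equiv), THF, 0 °C; then 12 (1.1 equiv), [Ir(cod)Cl]2 (2.5 mol%), (Sa,S,S)-O,O'-(1,1'-binaphthyl-2,2'-diyl) N,N-bis[1-(2-methoxyphenyl)ethyl]phosphoramidite (5 mol%, activated with n-PrNH2), THF, rt; H2O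
Reagents that add atoms: lithium bis(trimethylsilyl)amide, [Li]N([Si](C)(C)C)[Si](C)(C)C (supplies the lithium of 13 only)
Why: Branched-selective asymmetric allylic etherification: the cyclometalated complex of monovalent iridium adds oxidatively to 12 with loss of CO2 and tert-butoxide, and the aryloxide 13 attacks the aryl-substituted terminus of the resulting allyl complex of trivalent iridium anti to the metal. C2 is set here under control of the chiral phosphoramidite; the ortho-methoxyphenyl ligand variant is chosen because the electrophile is ortho-substituted. The electron-rich aryloxide is a poor leaving group, so the product should not re-ionise on the catalyst.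

Step 10
Reactants: 14 (S)-1-[2,4-bis(triisopropylsilyloxy)phenyl]prop-2-enyl 3-methoxy-2-(3-methylbut-2-enyl)-5-(triisopropylsilyloxy)-6-vinylphenyl ether
Product: 15 (2S)-2-[2,4-bis(triisopropylsilyloxy)phenyl]-7-methoxy-8-(3-methylbut-2-enyl)-5-(triisopropylsilyloxy)-2H-chromene
Conditions: second-generation Grubbs catalyst (H2IMes)(PCy3)Cl2Ru=CHPh (5 mol%), 1,4-benzoquinone (10 mol%), CH2Cl2 (5 mM), 40 °C, dark; then ethyl vinyl ether
Reagents that add atoms: none
Why: The ruthenium benzylidene exchanges by [2+2] cycloaddition and cycloreversion onto the monosubstituted allyl ether alkene, the new alkylidene adds across the C4a vinyl group within the molecule, and cycloreversion of that metallacyclobutane forms C3=C4 and a ruthenium methylidene that carries the chain; loss of ethylene drives the reaction. The closest known reaction type is ring-closing metathesis of 2-vinylphenyl allyl ethers to 2H-chromenes, 2-aryl cases included. Ring C closes as a six-membered ring from a 1,7-diene (counted through O1), and the two inner alkene carbons become the endocyclic, necessarily cis, C3=C4 bond. No stereocentre is formed; no bond to C2 is made or broken, so its configuration from step 9 is carried through. The step needs chemoselectivity among three alkenes: the two terminal ones react, while the trisubstituted prenyl alkene would need a more crowded metallacyclobutane and could only close a seven-membered ring. It also needs the allyl ether double bond to stay in place, since migration would erase C2 or lead to ring contraction; benzoquinone is added to intercept ruthenium hydrides, and the moderate temperature and short reaction time serve the same end. High dilution keeps intermolecular metathesis down.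

Step 11
Reactants: 15 (2S)-2-[2,4-bis(triisopropylsilyloxy)phenyl]-7-methoxy-8-(3-methylbut-2-enyl)-5-(triisopropylsilyloxy)-2H-chromene
Product: 16 (2S)-2-[2,4-bis(triisopropylsilyloxy)phenyl]-7-methoxy-8-(3-methylbut-2-enyl)-5-(triisopropylsilyloxy)chroman
Conditions: 2-O2NC6H4SO2NHNH2 (added in portions until 15 is consumed), Et3N, CH2Cl2, rt, dark
Reagents that add atoms: none
Why: Diimide reduction: the diimide formed at room temperature from the sulfonylhydrazide transfers two hydrogens in a concerted syn step to the cis-disubstituted, aryl-conjugated C3=C4 bond faster than to the trisubstituted prenyl alkene, and it cannot hydrogenolyse the benzylic C2–O1 bond or shift alkenes. Room temperature and exclusion of light guard against electrocyclic opening of the 2H-chromene, which would scramble C2.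

Step 12
Reactants: 16 (2S)-2-[2,4-bis(triisopropylsilyloxy)phenyl]-7-methoxy-8-(3-methylbut-2-enyl)-5-(triisopropylsilyloxy)chroman
Product: 17 (2S)-2-(2,4-dihydroxyphenyl)-7-methoxy-8-(3-methylbut-2-enyl)chroman-5-ol
Conditions: n-Bu4NF (3.5 equiv), AcOH (3.5 equiv), THF, 0 °C, Ar
Reagents that add atoms: none
Why: Fluoride-mediated desilylation of three aryl silyl ethers, driven by the Si–F bond. Buffering with acetic acid keeps the phenols protonated, so no 2'- or 4'-phenoxide can expel O1 through a quinone methide and racemise C2, and no acid strong enough to ionise C2–O1 or hydrate the prenyl group is present.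

## Compound list

1 | 2,4,6-trihydroxybenzaldehyde | O=Cc1c(O)cc(O)cc1O | starting material
2 | 2,6-dihydroxy-4-methoxybenzaldehyde | COc1cc(O)c(C=O)c(O)c1 | intermediate
3 | prenyl bromide (1-bromo-3-methylbut-2-ene) | CC(C)=CCBr | starting material
4 | 2,6-dihydroxy-4-methoxy-3-(3-methylbut-2-enyl)benzaldehyde | COc1cc(O)c(C=O)c(O)c1CC=C(C)C | intermediate
5 | 2-hydroxy-4-methoxy-3-(3-methylbut-2-enyl)-6-(triisopropylsilyloxy)benzaldehyde | COc1cc(O[Si](C(C)C)(C(C)C)C(C)C)c(C=O)c(O)c1CC=C(C)C | intermediate
6 | 3-methoxy-2-(3-methylbut-2-enyl)-5-(triisopropylsilyloxy)-6-vinylphenol | COc1cc(O[Si](C(C)C)(C(C)C)C(C)C)c(C=C)c(O)c1CC=C(C)C | intermediate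
7 | 2,4-dihydroxybenzaldehyde | O=Cc1ccc(O)cc1O | starting material
8 | 2,4-bis(triisopropylsilyloxy)benzaldehyde | O=Cc1ccc(O[Si](C(C)C)(C(C)C)C(C)C)cc1O[Si](C(C)C)(C(C)C)C(C)C | intermediate
9 | ethyl (E)-3-[2,4-bis(triisopropylsilyloxy)phenyl]prop-2-enoate | CCOC(=O)/C=C/c1ccc(O[Si](C(C)C)(C(C)C)C(C)C)cc1O[Si](C(C)C)(C(C)C)C(C)C | intermediate
10 | (E)-3-[2,4-bis(triisopropylsilyloxy)phenyl]prop-2-en-1-ol | OC/C=C/c1ccc(O[Si](C(C)C)(C(C)C)C(C)C)cc1O[Si](C(C)C)(C(C)C)C(C)C | intermediate
11 | lithium (E)-3-[2,4-bis(triisopropylsilyloxy)phenyl]prop-2-en-1-olate | [Li+].[O-]C/C=C/c1ccc(O[Si](C(C)C)(C(C)C)C(C)C)cc1O[Si](C(C)C)(C(C)C)C(C)C | intermediate (not isolated)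
12 | tert-butyl (E)-3-[2,4-bis(triisopropylsilyloxy)phenyl]prop-2-enyl carbonate | CC(C)(C)OC(=O)OC/C=C/c1ccc(O[Si](C(C)C)(C(C)C)C(C)C)cc1O[Si](C(C)C)(C(C)C)C(C)C | intermediate
13 | lithium 3-methoxy-2-(3-methylbut-2-enyl)-5-(triisopropylsilyloxy)-6-vinylphenolate | [Li+].COc1cc(O[Si](C(C)C)(C(C)C)C(C)C)c(C=C)c([O-])c1CC=C(C)C | intermediate (not isolated)
14 | (S)-1-[2,4-bis(triisopropylsilyloxy)phenyl]prop-2-enyl 3-methoxy-2-(3-methylbut-2-enyl)-5-(triisopropylsilyloxy)-6-vinylphenyl ether | COc1cc(O[Si](C(C)C)(C(C)C)C(C)C)c(C=C)c(c1CC=C(C)C)O[C@H](c1ccc(O[Si](C(C)C)(C(C)C)C(C)C)cc1O[Si](C(C)C)(C(C)C)C(C)C)C=C | intermediate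
15 | (2S)-2-[2,4-bis(triisopropylsilyloxy)phenyl]-7-methoxy-8-(3-methylbut-2-enyl)-5-(triisopropylsilyloxy)-2H-chromene | COc1cc(O[Si](C(C)C)(C(C)C)C(C)C)c2c(c1CC=C(C)C)O[C@H](c1ccc(O[Si](C(C)C)(C(C)C)C(C)C)cc1O[Si](C(C)C)(C(C)C)C(C)C)C=C2 | intermediate
16 | (2S)-2-[2,4-bis(triisopropylsilyloxy)phenyl]-7-methoxy-8-(3-methylbut-2-enyl)-5-(triisopropylsilyloxy)chroman | COc1cc(O[Si](C(C)C)(C(C)C)C(C)C)c2c(c1CC=C(C)C)O[C@H](c1ccc(O[Si](C(C)C)(C(C)C)C(C)C)cc1O[Si](C(C)C)(C(C)C)C(C)C)CC2 | intermediate
17 | (2S)-2-(2,4-dihydroxyphenyl)-7-methoxy-8-(3-methylbut-2-enyl)chroman-5-ol | COc1cc(O)c2c(c1CC=C(C)C)O[C@H](c1ccc(O)cc1O)CC2 | target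

## Step count and least certain steps

Total: 12 steps. Longest linear sequence: 8 steps (steps 1–4 then 9–12; the ring B branch, steps 5–8 then 9–12, is equally long).

Step 10 (key step). Most likely to go wrong: ruthenium-hydride-induced migration of the allyl ether double bond, which would destroy C2 or divert the closure, and slow turnover because both reacting alkenes are crowded (a styrene with two ortho substituents and an allylic carbon bearing the ortho-silyloxyaryl group), so that catalyst decay outruns ring closure. Engagement of the prenyl alkene with loss of isobutene is a lesser concern. Fallback, a relay ring-closing metathesis that sets out from 5 and comes back at 15: 5 would be olefinated with the ylide from hex-5-enyltriphenylphosphonium bromide and KOt-Bu to give the relay phenol 2-[(1Z)-hepta-1,6-dienyl]-5-methoxy-6-(3-methylbut-2-enyl)-3-(triisopropylsilyloxy)phenol F1. LiN(SiMe3)2 would convert it into its lithium aryloxide F2, and etherification with 12 under the conditions of step 9 would give the relay ether F3. With (H2IMes)(PCy3)Cl2Ru=CHPh the carbene should load on the unhindered terminal alkene of the tether, expel cyclopentene and so be delivered to C4, from where it closes onto the allyl ether to give 15.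

Step 9. Most likely to go wrong: loss of enantio- or regiocontrol. The bulky ortho-silyloxy group may distort the allyl complex and the electron-rich allyl terminus may ionise, leading to the linear ether or to C-allylation at the free ring position para to the aryloxide oxygen. Conversion may also be low with the doubly ortho-substituted aryloxide. Fallback, a resolution that sets out from 13 and 12 and comes back at 17: etherification with the achiral, less hindered catalyst from [Ir(cod)Cl]2 and P(OPh)3 should give racemic 14 F4. The conditions of steps 10, 11 and 12 would carry it through racemic 15 F5 and racemic 16 F6 to racemic 17 F7. Preparative chromatography of this polar triphenol on a cellulose tris(3,5-dimethylphenylcarbamate) stationary phase would then separate 17 from the (R)-enantiomer of 17 F8.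

Step 11. Most likely to go wrong: over-reduction of the prenyl alkene once diimide is in excess, since the rate gap between a cis-disubstituted ring alkene and a trisubstituted alkene is moderate, or incomplete reduction if the reagent decomposes first. Fallback, sets out from 15 and comes back at 16: homogeneous hydrogenation with RhCl(PPh3)3 under H2 (1 atm) in benzene–ethanol at rt. This works by alkene coordination and insertion at rhodium, whose rate falls steeply with alkene substitution, and not by concerted hydrogen transfer. New compound on this way: none F0.

Step 2. Most likely to go wrong: competing O-prenylation and a second C-prenylation, leaving little of the mono-C-prenyl product. Fallback, sets out from 2 and comes back at 4: mono-O-alkylation of 2 with 3-chloro-3-methylbut-1-yne (CuCl2 cat., DBU, MeCN, 0 °C) would give 2-hydroxy-4-methoxy-6-(2-methylbut-3-yn-2-yloxy)benzaldehyde F9. Semi-hydrogenation (H2, Pd on CaCO3 poisoned with Pb(OAc)2, quinoline) would give 2-hydroxy-4-methoxy-6-(2-methylbut-3-en-2-yloxy)benzaldehyde F10. Its aromatic Claisen rearrangement (toluene, 110 °C) moves the allyl unit with inversion to the only free ortho carbon and gives 4 with the C–C bond placed unambiguously.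

## Further compounds

F1 | step 10 | 2-[(1Z)-hepta-1,6-dienyl]-5-methoxy-6-(3-methylbut-2-enyl)-3-(triisopropylsilyloxy)phenol | COc1cc(O[Si](C(C)C)(C(C)C)C(C)C)c(/C=C\CCCC=C)c(O)c1CC=C(C)C
F2 | step 10 | lithium 2-[(1Z)-hepta-1,6-dienyl]-5-methoxy-6-(3-methylbut-2-enyl)-3-(triisopropylsilyloxy)phenolate | [Li+].COc1cc(O[Si](C(C)C)(C(C)C)C(C)C)c(/C=C\CCCC=C)c([O-])c1CC=C(C)C
F3 | step 10 | (S)-1-[2,4-bis(triisopropylsilyloxy)phenyl]prop-2-enyl 2-[(1Z)-hepta-1,6-dienyl]-5-methoxy-6-(3-methylbut-2-enyl)-3-(triisopropylsilyloxy)phenyl ether | COc1cc(O[Si](C(C)C)(C(C)C)C(C)C)c(/C=C\CCCC=C)c(c1CC=C(C)C)O[C@H](c1ccc(O[Si](C(C)C)(C(C)C)C(C)C)cc1O[Si](C(C)C)(C(C)C)C(C)C)C=C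
F4 | step 9 | racemic 14 | COc1cc(O[Si](C(C)C)(C(C)C)C(C)C)c(C=C)c(c1CC=C(C)C)OC(c1ccc(O[Si](C(C)C)(C(C)C)C(C)C)cc1O[Si](C(C)C)(C(C)C)C(C)C)C=C
F5 | step 9 | racemic 15 | COc1cc(O[Si](C(C)C)(C(C)C)C(C)C)c2c(c1CC=C(C)C)OC(c1ccc(O[Si](C(C)C)(C(C)C)C(C)C)cc1O[Si](C(C)C)(C(C)C)C(C)C)C=C2
F6 | step 9 | racemic 16 | COc1cc(O[Si](C(C)C)(C(C)C)C(C)C)c2c(c1CC=C(C)C)OC(c1ccc(O[Si](C(C)C)(C(C)C)C(C)C)cc1O[Si](C(C)C)(C(C)C)C(C)C)CC2
F7 | step 9 | racemic 17 | COc1cc(O)c2c(c1CC=C(C)C)OC(c1ccc(O)cc1O)CC2
F8 | step 9 | (2R)-2-(2,4-dihydroxyphenyl)-7-methoxy-8-(3-methylbut-2-enyl)chroman-5-ol | COc1cc(O)c2c(c1CC=C(C)C)O[C@@H](c1ccc(O)cc1O)CC2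
F0 | step 11 | none | none
F9 | step 2 | 2-hydroxy-4-methoxy-6-(2-methylbut-3-yn-2-yloxy)benzaldehyde | COc1cc(O)c(C=O)c(OC(C)(C)C#C)c1
F10 | step 2 | 2-hydroxy-4-methoxy-6-(2-methylbut-3-en-2-yloxy)benzaldehyde | COc1cc(O)c(C=O)c(OC(C)(C)C=C)c1
A1 | alternative 1 | 2-[(3R)-3-[2,4-bis(methoxymethoxy)phenyl]-3-(tert-butyldimethylsilyloxy)propyl]-5-methoxy-4-(3-methylbut-2-enyl)-3-(triisopropylsilyloxy)phenol | COc1cc(O)c(CC[C@@H](O[Si](C)(C)C(C)(C)C)c2ccc(OCOC)cc2OCOC)c(O[Si](C(C)C)(C(C)C)C(C)C)c1CC=C(C)C
A2 | alternative 1 | 3-methoxy-2-(3-methylbut-2-enyl)cyclobut-2-en-1-one | O=C1CC(OC)=C1CC=C(C)C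
A3 | alternative 1 | (5R)-5-[2,4-bis(methoxymethoxy)phenyl]-5-(tert-butyldimethylsilyloxy)pent-1-ynyl triisopropylsilyl ether | CC(C)[Si](OC#CCC[C@@H](O[Si](C)(C)C(C)(C)C)c1ccc(OCOC)cc1OCOC)(C(C)C)C(C)C
A4 | alternative 2 | (2S)-2-[2,4-bis(methoxymethoxy)phenyl]-7-methoxy-5-(methoxymethoxy)-8-(3-methylbut-2-enyl)chroman | COc1cc(OCOC)c2c(c1CC=C(C)C)O[C@H](c1ccc(OCOC)cc1OCOC)CC2
A5 | alternative 2 | 3-methoxy-5-(methoxymethoxy)-2-(3-methylbut-2-enyl)-6-(trimethylsilyl)phenyl trifluoromethanesulfonate | COc1cc(OCOC)c([Si](C)(C)C)c(OS(=O)(=O)C(F)(F)F)c1CC=C(C)C
A6 | alternative 2 | (1S)-3-chloro-1-[2,4-bis(methoxymethoxy)phenyl]propan-1-ol | O[C@H](c1ccc(OCOC)cc1OCOC)CCCl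
A7 | alternative 3 | (2S)-5-(tert-butyldimethylsilyloxy)-2-[4-(tert-butyldimethylsilyloxy)-2-hydroxyphenyl]-7-methoxy-8-(3-methylbut-2-enyl)chroman | COc1cc(O[Si](C)(C)C(C)(C)C)c2c(c1CC=C(C)C)O[C@H](c1ccc(O[Si](C)(C)C(C)(C)C)cc1O)CC2
A8 | alternative 3 | 3-(tert-butyldimethylsilyloxy)-2-(hydroxymethyl)-5-methoxy-6-(3-methylbut-2-enyl)phenol | COc1cc(O[Si](C)(C)C(C)(C)C)c(CO)c(O)c1CC=C(C)C
A9 | alternative 3 | 5-(tert-butyldimethylsilyloxy)-2-vinylphenol | C=Cc1ccc(O[Si](C)(C)C(C)(C)C)cc1O
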